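Fraction of the J charged per hour is the unit in which I compare these flasks, and Tuesday's, Saturday's, Sunday's, Friday's and both earlier runs hold E at 0.2 mol%.

common to all: E 0.2 mol%
- south-west: J 0.068 M; run made earlier
- east: J 0.22 M; run made earlier
- Tuesday's: J 0.080 M; time 20 h
- Saturday's: J 0.12 M; time 20 h
- Sunday's: J 0.20 M; time 20 h
- Friday's: J 0.30 M; time 20 h

| run | time / h | X / % |
|---|---|---|
| south-west | 2.00 | 9.2 |
| south-west | 4.00 | 17.4 |
| south-west | 6.00 | 22.4 |
| south-west | 8.00 | 22.3 |
| south-west | 10.0 | 25.6 |
| south-west | 12.0 | 25.9 |
| south-west | 15.0 | 26.9 |
| east | 1.00 | 16.7 |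
| east | 1.50 | 21.9 |
| east | 2.50 | 32.9 |
| east | 4.00 | 37.9 |
| east | 6.00 | 44.6 |
| east | 10.0 | 45.8 |
| east | 15.0 | 38.1 |

(each reading ± 1 percentage point)

- steps thought possible: J + E -> E + X; J -> Q; E + X -> E + Z
- "hardly changes" means that all values lie within two and a half points (for a concentration: within two and a half percent of the largest)

* amount of X at the end, in percent of the J charged for Tuesday's, Saturday's, Sunday's, Friday's, in this order
* how the row runs (hardly changes / falls all the way / rises all the way / rises, then falls / falls, then rises)

The steps thought possible are J + E → E + X, J → Q and E + X → E + Z. E comes back out of each step it enters, so I freeze c_E at its charge, which is a fixed share of the starting c_J. The two steps through E then run pseudo-first-order, each at a rate in proportion to the charge of J, while J → Q keeps its own pace.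

The first rung is the making of X. I read 0.167 h⁻¹ in the east run and 0.0460 h⁻¹ in the south-west run, a ratio of 3.63 for a ratio of charges of 3.24.

The next rung is the end of J. X flattens in both runs, and the east run reads more X at its top, 45.8%, than the south-west run at its last point, 26.9%.

The last rung is the erosion of X. I count the east run's fall from 45.8% to 38.1% between 10.0 h and 15.0 h as E + X → E + Z with nothing still made. That gives a half-life of 18.8 h, read with the scatter of two readings. Its product with the charge, 4.14 h·M, is my erosion product: the half-life of X times the c_J charged, at this loading of E.

It gives 51.8 h for Tuesday's flask, longer than the run, and 13.8 h for Friday's flask, shorter than the run. Over the second half of the time, X would keep 87.5% in Tuesday's flask and 60.5% in Friday's flask. The top climbs with charge and the kept share sinks, so I expect a row that rises, then falls, and I give no points of my own.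

The forecast says 28%, 32%, 33%, 29%, rises, then falls: “The row should rise, then fall”.

    J + E → E + X (k = 0.120 M⁻¹ s⁻¹)
    J → Q (k = 3.30 × 10⁻⁵ s⁻¹)
    E + X → E + Z (k = 0.0240 M⁻¹ s⁻¹)

The flasks end at 29.2%, 33.3%, 33.5% and 28.1%, so the row rises, then falls, turning at 0.16 M. In Friday's flask J stood at 2.28% at 10.0 h, with X at 45.5% and Z already at 21.5%. By 20.0 h in Friday's flask J was down to 0.0521%, Z was up to 40.4% and X had fallen to 28.1%, a net half-life of X of 14.4 h against 13.8 h from the product. In Tuesday's flask the product gives 51.8 h, and the half-life of X by that step is 50 h.

(Readings and results were computed with constants of no real substance; scatter was added.)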